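**Retrosynthetic overview**
1. Rings B and C and both ring-fusion stereocentres come last, from the open aryl cinnamyl ether 15, in one oxidative cascade: 6-endo arylation, 1,2-aryl shift (neoflavan to isoflavan skeleton), then O-closure of the dihydrofuran.
2. 15 is cut at the aryl–vinyl bond: ortho-metalated (R)-chromanol 10 plus the (E)-3-chloroallyl ether 12 (three-carbon linker from 1,3-dichloropropene).
3. The carbinol centre of 10 comes from asymmetric epoxidation and hydride opening of chromene 8.
4. Both halves derive from one chromenol, 7, made from cyclohexane-1,3-dione and prenal.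
5. Ring order: the two dimethylpyran rings (step 1), the two benzene rings (step 2), then rings B and C together (step 8).

Assumption: the (R,R)-Mn(salen) catalyst gives the (3R,4R)-epoxide here as it does with other 2,2-dimethylchromenes; if the sense is the opposite, the mirror-image catalyst is used. The lactate iodane is chosen as the enantiomer that leads to (6aR,11aR).

**Route**

Step 1
Reactants: 1 cyclohexane-1,3-dione; 2 3-methylbut-2-enal
Product: 4 2,2-dimethyl-2,6,7,8-tetrahydro-5H-chromen-5-one, via Knoevenagel oxatriene 3 (not isolated)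
Conditions: ethylenediammonium diacetate (10 mol %), MeOH, 50 °C
Reagents that add atoms: none
Why: Knoevenagel condensation at C2 of the dione followed by oxa-6π ring closure (formal [3+3] annulation) builds the 2,2-dimethylpyran ring, and no stereocentre is formed.

Step 2
Reactants: 4 2,2-dimethyl-2,6,7,8-tetrahydro-5H-chromen-5-one
Product: 7 2,2-dimethyl-2H-chromen-5-ol, via lithium dienolate 5 (not isolated), via dienone tautomer 6 (not isolated)
Conditions: LDA (1.1 equiv), THF, −78 °C; PhS(Cl)=NtBu (1.2 equiv), −78 °C to rt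
Reagents that add atoms: none
Why: Kinetic α'-deprotonation of the vinylogous ester and Mukaiyama dehydrogenation of the enolate give the cross-conjugated dienone, which tautomerises to the phenol (aromatisation).

Step 3
Reactants: 7 2,2-dimethyl-2H-chromen-5-ol
Product: 8 5-(methoxymethoxy)-2,2-dimethyl-2H-chromene
Conditions: MOMCl, K2CO3, acetone, rt
Reagents that add atoms: chloromethyl methyl ether, COCCl
Why: Phenol O-alkylation installs the MOM group, which protects the phenol during oxidation and later serves as ortho-directing group and internal O-nucleophile.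

Step 4
Reactants: 8 5-(methoxymethoxy)-2,2-dimethyl-2H-chromene
Product: 9 (3R,4R)-3,4-epoxy-5-(methoxymethoxy)-2,2-dimethylchromane
Conditions: (R,R)-Jacobsen Mn(salen)Cl (4 mol %), 4-phenylpyridine N-oxide (20 mol %), aq NaOCl (pH 11.3), CH2Cl2, 0 °C
Reagents that add atoms: sodium hypochlorite, [Na+].[O-]Cl
Why: Jacobsen–Katsuki epoxidation of a cis-disubstituted 2,2-dimethylchromene, the best substrate class for this catalyst, sets C3 (and C4) by catalyst-controlled face selection.

Step 5
Reactants: 9 (3R,4R)-3,4-epoxy-5-(methoxymethoxy)-2,2-dimethylchromane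
Product: 10 (3R)-5-(methoxymethoxy)-2,2-dimethylchroman-3-ol
Conditions: LiAlH4, THF, 0 °C (crude epoxide used at once)
Reagents that add atoms: none
Why: Hydride opens the epoxide at the benzylic C4 (C3 is shielded by the quaternary C2), so the C3–O bond is untouched and the (R) carbinol is retained.

Step 6
Reactants: 7 2,2-dimethyl-2H-chromen-5-ol; 11 (E)-1,3-dichloroprop-1-ene
Product: 12 5-{[(2E)-3-chloroprop-2-en-1-yl]oxy}-2,2-dimethyl-2H-chromene
Conditions: K2CO3, DMF, rt
Reagents that add atoms: none
Why: Williamson etherification occurs only at the allylic chloride, leaving the vinylic chloride and the E geometry intact.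

Step 7
Reactants: 10 (3R)-5-(methoxymethoxy)-2,2-dimethylchroman-3-ol; 12 5-{[(2E)-3-chloroprop-2-en-1-yl]oxy}-2,2-dimethyl-2H-chromene
Product: 15 (3R)-6-{(1E)-3-[(2,2-dimethyl-2H-chromen-5-yl)oxy]prop-1-en-1-yl}-5-(methoxymethoxy)-2,2-dimethylchroman-3-ol, via dilithio species 13 (not isolated), via arylzinc chloride 14 (not isolated)
Conditions: n-BuLi (2.3 equiv), THF, 0 °C to rt; ZnCl2 (1.2 equiv), 0 °C; 12 (1.1 equiv), XPhos Pd G3 (2 mol %), 45 °C
Reagents that add atoms: none
Why: MOM-directed ortho-lithiation at the only position ortho to OMOM (the 3-OH rides as its alkoxide), Li-to-Zn transmetalation and Negishi coupling at the vinylic C–Cl bond proceed with retention of the E geometry and touch no stereocentre.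

Step 8
Reactants: 15 (3R)-6-{(1E)-3-[(2,2-dimethyl-2H-chromen-5-yl)oxy]prop-1-en-1-yl}-5-(methoxymethoxy)-2,2-dimethylchroman-3-ol
Product: 16 target pterocarpan CNP0126417.1 (6aR,11aR; carbinol R)
Conditions: C2-symmetric dimethyl 2,2'-{[2-(diacetoxy-λ3-iodanyl)-1,3-phenylene]bis(oxy)}dipropanoate (1.2 equiv, the enantiomer that delivers 6aR,11aR), BF3·OEt2 (20 mol %), CH2Cl2/CF3CH2OH 4:1, −78 to −30 °C
Reagents that add atoms: none
Why: Proposed new method: the chiral λ3-iodane adds face-selectively to the electron-rich E-styrene at the CH2O-bearing carbon, the chromenyl ring closes 6-endo (anti) on the benzylic cation, the now trans-disposed dioxygenated aryl displaces ArI through a phenonium ion (1,2-aryl shift with inversion, which fixes C6a), and the A-ring-stabilised C11a cation is captured by the MOM-ether oxygen with loss of the MOM cation, the obligatory cis fusion fixing C11a; the closest known reaction types are the iodine(III) oxidative rearrangement and migratory geminal difunctionalisation of β-substituted styrenes through phenonium ions and the iodonium-induced 6-endo arylcyclisation of aryl cinnamyl ethers to trans-3-iodo-4-arylchromans.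

**Compound list**
1 | cyclohexane-1,3-dione | O=C1CCCC(=O)C1 | starting material
2 | 3-methylbut-2-enal (prenal) | CC(C)=CC=O | starting material
3 | 2-(3-methylbut-2-en-1-ylidene)cyclohexane-1,3-dione | CC(C)=CC=C1C(=O)CCCC1=O | intermediate (not isolated)
4 | 2,2-dimethyl-2,6,7,8-tetrahydro-5H-chromen-5-one | CC1(C)C=CC2=C(O1)CCCC2=O | intermediate
5 | lithium 2,2-dimethyl-7,8-dihydro-2H-chromen-5-olate | [Li]OC1=CCCC2=C1C=CC(C)(C)O2 | intermediate (not isolated)
6 | 2,2-dimethyl-2,8-dihydro-5H-chromen-5-one | O=C1C=CCC2=C1C=CC(C)(C)O2 | intermediate (not isolated)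
7 | 2,2-dimethyl-2H-chromen-5-ol | CC1(C)C=Cc2c(O)cccc2O1 | intermediate
8 | 5-(methoxymethoxy)-2,2-dimethyl-2H-chromene | COCOc1cccc2OC(C)(C)C=Cc12 | intermediate
9 | (3R,4R)-3,4-epoxy-5-(methoxymethoxy)-2,2-dimethylchromane | COCOc1cccc2OC(C)(C)[C@@H]3O[C@@H]3c12 | intermediate
10 | (3R)-5-(methoxymethoxy)-2,2-dimethylchroman-3-ol | COCOc1cccc2OC(C)(C)[C@H](O)Cc12 | intermediate
11 | (E)-1,3-dichloroprop-1-ene | ClC/C=C/Cl | starting material
12 | 5-{[(2E)-3-chloroprop-2-en-1-yl]oxy}-2,2-dimethyl-2H-chromene | CC1(C)C=Cc2c(OC/C=C/Cl)cccc2O1 | intermediate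
13 | lithium (3R)-6-lithio-5-(methoxymethoxy)-2,2-dimethylchroman-3-olate | COCOc1c([Li])ccc2OC(C)(C)[C@H](O[Li])Cc12 | intermediate (not isolated)
14 | lithium (3R)-6-(chlorozincio)-5-(methoxymethoxy)-2,2-dimethylchroman-3-olate | COCOc1c([Zn]Cl)ccc2OC(C)(C)[C@H](O[Li])Cc12 | intermediate (not isolated)
15 | (3R)-6-{(1E)-3-[(2,2-dimethyl-2H-chromen-5-yl)oxy]prop-1-en-1-yl}-5-(methoxymethoxy)-2,2-dimethylchroman-3-ol | COCOc1c(/C=C/COc3cccc4OC(C)(C)C=Cc34)ccc2OC(C)(C)[C@H](O)Cc12 | intermediate
16 | (6aR,11aR)-pterocarpan with a 2,2-dimethyl-2H-pyran fused at O3/C4 and a (3R)-3-hydroxy-2,2-dimethyldihydropyran fused at O9/C10 (CNP0126417.1) | CC1(C)C=Cc2c(ccc3c2OC[C@H]2c4ccc5c(c4O[C@@H]32)C[C@@H](O)C(C)(C)O5)O1 | target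

**Step count and risks**

Total: 8 steps. Longest linear sequence: 7 steps (1, 2, 3, 4, 5, 7, 8); step 6 is the only side branch, from the shared chromenol 7.

The step most likely to fail is step 8, the proposed new cascade. The iodane may also attack the 2,2-dimethylchromene alkene of ring A, although that alkene is shielded by the gem-dimethyl carbon and gives only a secondary cation. It may instead form diaryliodonium salts with the resorcinol-type rings, the cinnamyl ether may ionise, or face control may be incomplete. The fallback uses known chemistry, sets out from 10 and 7 and comes back at 16. Ortho-lithiation of 10 and iodine give (3R)-6-iodo-5-(methoxymethoxy)-2,2-dimethylchroman-3-ol F1, and HCl in MeOH removes the MOM group to give (3R)-6-iodo-2,2-dimethylchromane-3,5-diol F2. Propargyl bromide and K2CO3 convert 7 into 2,2-dimethyl-5-(prop-2-yn-1-yloxy)-2H-chromene F3, and gold(I)-catalysed 6-endo hydroarylation gives 8,8-dimethyl-2H,8H-pyrano[2,3-f]chromene F4. Palladium-catalysed Heck oxyarylation of F4 with F2 (Pd(OAc)2, Ag2CO3, acetone, 60 °C) gives the cis-fused pterocarpans. Because the carbinol centre is already set, they form as two diastereomers, 16 and the (6aS,11aS) isomer of 16 F5, which are separated by chromatography.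

The second is step 7. The vinylic chloride may insert slowly, and Pd(0) may ionise the allylic aryl ether of 12 or of the product. The fallback forms the aryl–vinyl bond by carbonyl addition and the ether last; it sets out from 10 and 7 and comes back at 15. The dilithio species from 10 is added to 3-(dimethylamino)acrolein and worked up with dilute acid to give (2E)-3-[(3R)-3-hydroxy-5-(methoxymethoxy)-2,2-dimethylchroman-6-yl]prop-2-enal F6. Luche reduction gives (3R)-6-[(1E)-3-hydroxyprop-1-en-1-yl]-5-(methoxymethoxy)-2,2-dimethylchroman-3-ol F7, and a Mitsunobu reaction of its primary allylic hydroxyl with 7 (PPh3, DIAD) gives 15.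

The third is step 4. The epoxide carries two ortho oxygens and is very acid-labile, and the peri OMOM group may lower the ee. The fallback sets the carbinol by ketone reduction instead; it sets out from 8 and comes back at 10. Dimethyldioxirane gives racemic cis-3,4-epoxy-5-(methoxymethoxy)-2,2-dimethylchromane F8, InCl3 (5 mol %) isomerises it by a Meinwald hydride shift to 5-(methoxymethoxy)-2,2-dimethylchroman-3-one F9, and (S)-Me-CBS with BH3·SMe2 (quaternary C2 side as the large group) reduces it to 10.

**Further compounds**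
F1 | step 8 | (3R)-6-iodo-5-(methoxymethoxy)-2,2-dimethylchroman-3-ol | COCOc1c(I)ccc2OC(C)(C)[C@H](O)Cc12
F2 | step 8 | (3R)-6-iodo-2,2-dimethylchromane-3,5-diol | Oc1c(I)ccc2OC(C)(C)[C@H](O)Cc12
F3 | step 8 | 2,2-dimethyl-5-(prop-2-yn-1-yloxy)-2H-chromene | CC1(C)C=Cc2c(OCC#C)cccc2O1
F4 | step 8 | 8,8-dimethyl-2H,8H-pyrano[2,3-f]chromene | CC1(C)C=Cc2c(O1)ccc3C=CCOc23
F5 | step 8 | (6aS,11aS) isomer of 16 | CC1(C)C=Cc2c(ccc3c2OC[C@@H]2c4ccc5c(c4O[C@H]32)C[C@@H](O)C(C)(C)O5)O1
F6 | step 7 | (2E)-3-[(3R)-3-hydroxy-5-(methoxymethoxy)-2,2-dimethylchroman-6-yl]prop-2-enal | COCOc1c(/C=C/C=O)ccc2OC(C)(C)[C@H](O)Cc12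
F7 | step 7 | (3R)-6-[(1E)-3-hydroxyprop-1-en-1-yl]-5-(methoxymethoxy)-2,2-dimethylchroman-3-ol | COCOc1c(/C=C/CO)ccc2OC(C)(C)[C@H](O)Cc12
F8 | step 4 | racemic cis-3,4-epoxy-5-(methoxymethoxy)-2,2-dimethylchromane | COCOc1cccc2OC(C)(C)C3OC3c12
F9 | step 4 | 5-(methoxymethoxy)-2,2-dimethylchroman-3-one | COCOc1cccc2OC(C)(C)C(=O)Cc12
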